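**Plan**
- Retrosynthesis: cut the C-7–O bond (allylic hydroxylation), then C-13=C-14 (olefination of a methyl ketone), then both ring bonds C-4–C-5 and C-9–C-10 in one oxidative radical bicyclisation of a 2-methyl-3-oxo ester polyene (C-3 oxygen as a removable helper), then C-1–C-2 (dianion alkylation).
- Forward: geranylacetone ketal is turned into its ω-bromide and joined to the dianion of 8-phenylmenthyl 2-methylacetoacetate; ring A and then ring B close in one cascade; the C-3 oxygen is removed, the side chain completed, C-19 acetylated and C-7 hydroxylated.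
- Enabling feature: rings A and B are a trans-decalin whose C-4, C-5, C-10, C-9 and C-8 sit in the 1,5-diene spacing of a polyprenoid chain, as in the biosynthetic folding. C-4 carries the oxidised C-19 next to C-3, so C-3/C-4/C-19 can begin as a β-keto ester, and the C-8(17) methylene is the alkene left by the terminating step.
- Stereochemistry: bought (−)-8-phenylmenthol controls the face at C-4; chair–chair folding of the E,E-diene relays C-5, C-10 and C-9 in the same event; C-7 comes from an axial ene/[2,3] hydroxylation; 13E comes from the olefination.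

Key step: step 6

Assumption: the sense of facial control by the (1R,2S,5R)-8-phenylmenthyl ester is taken from the π-shielding model applied to the dipole-minimised radical conformer; should it prove opposite, the (1S,2R,5S) alcohol would be used in the same route.
Numbering: labdane numbering (C-1 to C-20) is used for all intermediates, including the open-chain precursors.

**Step 1**
Reactants: 1 (5E)-geranylacetone
Product: 2 2-[(3E)-4,8-dimethylnona-3,7-dien-1-yl]-2-methyl-1,3-dioxolane
Conditions: HOCH2CH2OH, PPTS (cat.), toluene, Dean–Stark, reflux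
Reagents that add atoms: ethylene glycol, OCCO
Why: Acid-catalysed ketalisation with azeotropic removal of water masks the methyl ketone against the dianion of step 5 and the hydride of step 7; no stereocentre is formed.

**Step 2**
Reactants: 2 geranylacetone ethylene ketal
Product: 3 (2E,6E)-2,6-dimethyl-9-(2-methyl-1,3-dioxolan-2-yl)nona-2,6-dien-1-ol
Conditions: SeO2 (cat.), t-BuOOH, salicylic acid (cat.), CH2Cl2, 0 °C to 25 °C
Reagents that add atoms: selenium dioxide (oxygen carrier), O=[Se]=O; tert-butyl hydroperoxide (terminal oxygen source), CC(C)(C)OO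
Why: Catalytic SeO2 allylic oxidation (ene reaction, then [2,3]-sigmatropic shift) should attack the more accessible terminal trisubstituted alkene and hydroxylate its E-methyl group, giving the E-allylic alcohol.

**Step 3**
Reactants: 3 the ω-hydroxy ketal
Product: 4 2-[(3E,7E)-9-bromo-4,8-dimethylnona-3,7-dien-1-yl]-2-methyl-1,3-dioxolane
Conditions: PPh3, CBr4, CH2Cl2, −20 °C to 0 °C
Reagents that add atoms: carbon tetrabromide, BrC(Br)(Br)Br
Why: Appel bromination converts the primary allylic alcohol into the bromide under neutral conditions that spare the ketal and the alkene geometry.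

**Step 4**
Reactants: 5 (−)-8-phenylmenthol [(1R,2S,5R)-5-methyl-2-(2-phenylpropan-2-yl)cyclohexan-1-ol]; 6 ethyl 2-methyl-3-oxobutanoate
Product: 7 (1R,2S,5R)-8-phenylmenthyl 2-methyl-3-oxobutanoate (both C-2 epimers)
Conditions: DMAP (0.3 equiv), toluene, reflux, 4 Å molecular sieves to remove EtOH
Reagents that add atoms: none
Why: DMAP-catalysed transesterification of a 3-oxo ester (through the acylketene) loads the auxiliary; the epimeric C-2 centre is of no consequence because it becomes planar in steps 5 and 6.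

**Step 5**
Reactants: 7 8-phenylmenthyl 2-methylacetoacetate; 4 the allylic bromide
Product: 9 (1R,2S,5R)-8-phenylmenthyl (6E,10E)-2,6,10-trimethyl-13-(2-methyl-1,3-dioxolan-2-yl)-3-oxotrideca-6,10-dienoate, via sodium lithium dianion 8 (not isolated)
Conditions: NaH, THF, 0 °C; n-BuLi, 0 °C; then 4, 0 °C to 25 °C; aq. NH4Cl
Reagents that add atoms: none
Why: γ-Alkylation of an acetoacetate 1,3-dianion: the more basic terminal carbanion of 8 displaces the primary allylic bromide by SN2, joining C-1 to C-2 with both E alkenes untouched.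

**Step 6**
Reactants: 9 the polyene 3-oxo ester
Product: 12 (1R,2S,5R)-8-phenylmenthyl 13,13-(ethylenedioxy)-3-oxo-14,15-dinorlabd-8(17)-en-19-oate (4β-ester; 5α-H; 9α-H; 10β-methyl), via acyclic C-4 radical 10 (not isolated), via bicyclic C-8 radical 11 (not isolated)
Conditions: Mn(OAc)3·2H2O (2.2 equiv), Cu(OAc)2·H2O (1 equiv), degassed EtOH, 25–40 °C
Reagents that add atoms: none
Why: Mn(OAc)3 oxidises the manganese enolate of the 2-methyl-3-oxo ester to the C-4 radical 10, which adds to C-5 of the 5(10)-alkene; the tertiary C-10 radical then adds to C-9 of the 8(9)-alkene, so the C-4–C-5 and C-9–C-10 bonds form in one cascade, and the tertiary C-8 radical 11 is oxidised by Cu(OAc)2 through an alkylcopper species that loses a C-17 hydrogen to give the exocyclic 8(17)-alkene. The closest known reaction type is the Mn(OAc)3/Cu(OAc)2 oxidative free-radical polyene cyclisation of 2-alkyl-3-oxo esters, including esters of phenylmenthol-type auxiliaries. Ring A closes 6-endo-trig and ring B closes 6-endo-trig, both through chair transition states. C-4 is set by the auxiliary, whose phenyl ring covers one face of the planar radical in the dipole-minimised conformer (ester trans to the ketone oxygen about C-3–C-4, which also places the ester axial); C-5 and C-10 follow from anti addition across the E 5(10)-alkene (trans ring fusion), and C-9 from the E 8(9)-alkene in the chair (side chain equatorial). The step needs the cascade to stop after two rings and to end in the exocyclic alkene: the chain beyond C-12 holds no alkene because C-13 is masked as a ketal, and the copper-mediated elimination should prefer the unhindered methyl hydrogens; a minor ring diastereomer should be removable by chromatography because the auxiliary makes the two series diastereomers.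

**Step 7**
Reactants: 12 the bicyclic keto ester ketal
Product: 14 (1R,2S,5R)-8-phenylmenthyl 3β-hydroxy-13-oxo-14,15-dinorlabd-8(17)-en-19-oate, via 3β-hydroxy ketal 13 (not isolated)
Conditions: NaBH4, MeOH/THF, 0 °C; then 1 M aq. HCl, THF, 25 °C
Reagents that add atoms: water (supplies the C-13 carbonyl oxygen), O
Why: NaBH4 reduces only the C-3 ketone (axial hydride delivery from the α face should give the equatorial 3β-alcohol; the configuration is immaterial because the centre is removed in step 9) and the acidic work-up hydrolyses the ketal.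

**Step 8**
Reactants: 14 the 3β-hydroxy ketone
Product: 15 (1R,2S,5R)-8-phenylmenthyl 13-oxo-3β-(phenoxycarbonothioyloxy)-14,15-dinorlabd-8(17)-en-19-oate
Conditions: PhOC(S)Cl, pyridine, DMAP (cat.), CH2Cl2, 25 °C
Reagents that add atoms: O-phenyl chlorothionoformate, S=C(Cl)Oc1ccccc1
Why: DMAP-catalysed thioacylation gives the thionocarbonate for Barton–McCombie deoxygenation without strong base, so the β-hydroxy ester cannot undergo retro-aldol cleavage.

**Step 9**
Reactants: 15 the thionocarbonate
Product: 16 (1R,2S,5R)-8-phenylmenthyl 13-oxo-14,15-dinorlabd-8(17)-en-19-oate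
Conditions: Bu3SnH, AIBN (cat.), toluene, 100 °C
Reagents that add atoms: none
Why: Barton–McCombie deoxygenation: the stannyl radical adds to the thiocarbonyl, the C-3–O bond fragments and the secondary C-3 radical takes hydrogen from Bu3SnH, removing the helper oxygen of ring A.

**Step 10**
Reactants: 16 the methyl ketone
Product: 17 15-ethyl 19-[(1R,2S,5R)-8-phenylmenthyl] labda-8(17),13E-diene-15,19-dioate
Conditions: (EtO)2P(O)CH2CO2Et, NaH, THF, 0 °C to 50 °C
Reagents that add atoms: triethyl phosphonoacetate, CCOC(=O)CP(=O)(OCC)OCC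
Why: Horner–Wadsworth–Emmons olefination of the methyl ketone adds C-14 and C-15; the stabilised phosphonate should give mainly the 13E ester (ester trans to the larger C-12 chain), the minor 13Z isomer being separable by chromatography, while the hindered C-19 ester without α-hydrogen is inert.

**Step 11**
Reactants: 17 the diester
Product: 18 labda-8(17),13E-diene-15,19-diol
Conditions: LiAlH4, THF, 0 °C then 65 °C; aq. NaOH work-up
Reagents that add atoms: none
Why: LiAlH4 reduces the conjugated ester 1,2 to the allylic alcohol and, on warming, the hindered axial C-19 ester to the neopentyl alcohol, releasing the auxiliary for recovery.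

**Step 12**
Reactants: 18 the 15,19-diol
Product: 19 15-(tert-butyldimethylsilyloxy)labda-8(17),13E-dien-19-ol
Conditions: TBSCl (1.05 equiv), imidazole, CH2Cl2, −20 °C to 0 °C
Reagents that add atoms: tert-butyldimethylsilyl chloride, CC(C)(C)[Si](C)(C)Cl
Why: Silylation under kinetic control: the unhindered allylic C-15 hydroxyl should react much faster than the neopentyl, axial C-19 hydroxyl.

**Step 13**
Reactants: 19 the mono-silyl ether
Product: 20 15-(tert-butyldimethylsilyloxy)labda-8(17),13E-dien-19-yl acetate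
Conditions: Ac2O, pyridine, DMAP (cat.), CH2Cl2, 25 °C
Reagents that add atoms: acetic anhydride, CC(=O)OC(C)=O
Why: DMAP-catalysed acetylation of the remaining primary alcohol installs the C-19 acetate.

**Step 14**
Reactants: 20 the acetate silyl ether
Product: 21 15-(tert-butyldimethylsilyloxy)-7α-hydroxylabda-8(17),13E-dien-19-yl acetate
Conditions: SeO2 (0.5 equiv), t-BuOOH, CH2Cl2, 0 °C to 25 °C
Reagents that add atoms: selenium dioxide (oxygen carrier), O=[Se]=O; tert-butyl hydroperoxide (terminal oxygen source), CC(C)(C)OO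
Why: SeO2 allylic hydroxylation of the 1,1-disubstituted 8(17)-alkene: ene reaction at C-17 with loss of the axial 7α-hydrogen (a CH2 group reacts before the C-9 methine) and a [2,3]-shift returning oxygen axially to C-7 should give the 7α-alcohol, while the side-chain alkene is deactivated by its allylic silyloxy group.

**Step 15**
Reactants: 21 the 7α-hydroxy silyl ether
Product: 22 (4S,5R,7R,9R,10S)-7α,15-dihydroxylabda-8(17),13E-dien-19-yl acetate (target)
Conditions: HF·pyridine, THF/pyridine, 0 °C to 25 °C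
Reagents that add atoms: none
Why: Fluoride cleaves the primary allylic silyl ether, and the pyridine-buffered medium should leave the acetate and the allylic alcohol untouched.

**Compound list**
1 | (5E)-geranylacetone, (5E)-6,10-dimethylundeca-5,9-dien-2-one | CC(=O)CC/C=C(\C)CCC=C(C)C | starting material
2 | 2-[(3E)-4,8-dimethylnona-3,7-dien-1-yl]-2-methyl-1,3-dioxolane | CC1(CC/C=C(\C)CCC=C(C)C)OCCO1 | intermediate
3 | (2E,6E)-2,6-dimethyl-9-(2-methyl-1,3-dioxolan-2-yl)nona-2,6-dien-1-ol | CC1(CC/C=C(\C)CC/C=C(\C)CO)OCCO1 | intermediate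
4 | 2-[(3E,7E)-9-bromo-4,8-dimethylnona-3,7-dien-1-yl]-2-methyl-1,3-dioxolane | CC1(CC/C=C(\C)CC/C=C(\C)CBr)OCCO1 | intermediate
5 | (−)-8-phenylmenthol, (1R,2S,5R)-5-methyl-2-(2-phenylpropan-2-yl)cyclohexan-1-ol | CC(C)(c1ccccc1)[C@@H]1CC[C@@H](C)C[C@H]1O | starting material (auxiliary, recovered in step 11)
6 | ethyl 2-methyl-3-oxobutanoate (racemic) | CCOC(=O)C(C)C(C)=O | starting material
7 | (1R,2S,5R)-8-phenylmenthyl 2-methyl-3-oxobutanoate (C-2 epimers) | CC(C)(c1ccccc1)[C@@H]1CC[C@@H](C)C[C@H]1OC(=O)C(C)C(C)=O | intermediate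
8 | sodium lithium 1,3-dianion of 7 | CC(C)(c1ccccc1)[C@@H]1CC[C@@H](C)C[C@H]1OC(=O)[C-](C)C(=O)[CH2-].[Na+].[Li+] | intermediate (not isolated)
9 | (1R,2S,5R)-8-phenylmenthyl (6E,10E)-2,6,10-trimethyl-13-(2-methyl-1,3-dioxolan-2-yl)-3-oxotrideca-6,10-dienoate | CC(C)(c1ccccc1)[C@@H]1CC[C@@H](C)C[C@H]1OC(=O)C(C)C(=O)CC/C(C)=C/CC/C(C)=C/CCC1(C)OCCO1 | intermediate
10 | acyclic C-4 radical of 9 (tertiary radical between ester and ketone) | CC(C)(c1ccccc1)[C@@H]1CC[C@@H](C)C[C@H]1OC(=O)[C](C)C(=O)CC/C(C)=C/CC/C(C)=C/CCC1(C)OCCO1 | intermediate (not isolated)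
11 | bicyclic tertiary C-8 radical (trans-decalin, before loss of a C-17 hydrogen) | C[C]1CC[C@H]2[C@@](C)(C(=O)O[C@@H]3C[C@H](C)CC[C@H]3C(C)(C)c3ccccc3)C(=O)CC[C@]2(C)[C@H]1CCC1(C)OCCO1 | intermediate (not isolated)
12 | (1R,2S,5R)-8-phenylmenthyl 13,13-(ethylenedioxy)-3-oxo-14,15-dinorlabd-8(17)-en-19-oate | C=C1CC[C@H]2[C@@](C)(C(=O)O[C@@H]3C[C@H](C)CC[C@H]3C(C)(C)c3ccccc3)C(=O)CC[C@]2(C)[C@H]1CCC1(C)OCCO1 | intermediate
13 | (1R,2S,5R)-8-phenylmenthyl 13,13-(ethylenedioxy)-3β-hydroxy-14,15-dinorlabd-8(17)-en-19-oate | C=C1CC[C@H]2[C@@](C)(C(=O)O[C@@H]3C[C@H](C)CC[C@H]3C(C)(C)c3ccccc3)[C@@H](O)CC[C@]2(C)[C@H]1CCC1(C)OCCO1 | intermediate (not isolated)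
14 | (1R,2S,5R)-8-phenylmenthyl 3β-hydroxy-13-oxo-14,15-dinorlabd-8(17)-en-19-oate | C=C1CC[C@H]2[C@@](C)(C(=O)O[C@@H]3C[C@H](C)CC[C@H]3C(C)(C)c3ccccc3)[C@@H](O)CC[C@]2(C)[C@H]1CCC(C)=O | intermediate
15 | (1R,2S,5R)-8-phenylmenthyl 13-oxo-3β-(phenoxycarbonothioyloxy)-14,15-dinorlabd-8(17)-en-19-oate | C=C1CC[C@H]2[C@@](C)(C(=O)O[C@@H]3C[C@H](C)CC[C@H]3C(C)(C)c3ccccc3)[C@@H](OC(=S)Oc3ccccc3)CC[C@]2(C)[C@H]1CCC(C)=O | intermediate
16 | (1R,2S,5R)-8-phenylmenthyl 13-oxo-14,15-dinorlabd-8(17)-en-19-oate | C=C1CC[C@H]2[C@@](C)(C(=O)O[C@@H]3C[C@H](C)CC[C@H]3C(C)(C)c3ccccc3)CCC[C@]2(C)[C@H]1CCC(C)=O | intermediate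
17 | 15-ethyl 19-[(1R,2S,5R)-8-phenylmenthyl] labda-8(17),13E-diene-15,19-dioate | C=C1CC[C@H]2[C@@](C)(C(=O)O[C@@H]3C[C@H](C)CC[C@H]3C(C)(C)c3ccccc3)CCC[C@]2(C)[C@H]1CC/C(C)=C/C(=O)OCC | intermediate
18 | labda-8(17),13E-diene-15,19-diol | C=C1CC[C@H]2[C@@](C)(CO)CCC[C@]2(C)[C@H]1CC/C(C)=C/CO | intermediate
19 | 15-(tert-butyldimethylsilyloxy)labda-8(17),13E-dien-19-ol | C=C1CC[C@H]2[C@@](C)(CO)CCC[C@]2(C)[C@H]1CC/C(C)=C/CO[Si](C)(C)C(C)(C)C | intermediate
20 | 15-(tert-butyldimethylsilyloxy)labda-8(17),13E-dien-19-yl acetate | C=C1CC[C@H]2[C@@](C)(COC(C)=O)CCC[C@]2(C)[C@H]1CC/C(C)=C/CO[Si](C)(C)C(C)(C)C | intermediate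
21 | 15-(tert-butyldimethylsilyloxy)-7α-hydroxylabda-8(17),13E-dien-19-yl acetate | C=C1[C@H](O)C[C@H]2[C@@](C)(COC(C)=O)CCC[C@]2(C)[C@H]1CC/C(C)=C/CO[Si](C)(C)C(C)(C)C | intermediate
22 | (4S,5R,7R,9R,10S)-7α,15-dihydroxylabda-8(17),13E-dien-19-yl acetate | C=C1[C@H](O)C[C@H]2[C@@](C)(COC(C)=O)CCC[C@]2(C)[C@H]1CC/C(C)=C/CO | target

**Totals**
Total step count: 15. Longest linear sequence: 14 steps (steps 1–3 and 5–15; step 4 prepares the auxiliary ester).

**Steps most likely to fail**

Step 6. The ketal may be partly lost and the facial control by the auxiliary may be weaker in ethanol, a less acidic medium than the acetic acid in which such auxiliary-controlled cascades are usually run; early copper oxidation of the monocyclic radical is a further risk. Fallback: setting out from 9, the ketal is removed first (PPTS, acetone/H2O) to give the open-chain diketo ester F1. F1 is cyclised with Mn(OAc)3·2H2O and Cu(OAc)2·H2O in acetic acid at 25 °C to the bicyclic 3,13-dione F2; the side-chain methyl ketone is enolised by Mn(OAc)3 far less readily than the 3-oxo ester. Only the unhindered C-13 ketone is then ketalised (1,2-bis(trimethylsilyloxy)ethane, TMSOTf, CH2Cl2, −78 °C), the C-3 ketone being shielded by the quaternary C-4, and the route is rejoined at 12.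

Step 10. E selectivity in the olefination of a methyl ketone may be incomplete, and enolisation may compete with addition. Fallback (stereospecific): setting out from 16, LiN(i-Pr)2 (LDA) and ClP(O)(OEt)2 give the terminal enol phosphate F3, which with further LDA eliminates in the same pot to the terminal alkyne F4. Zirconium-catalysed methylalumination (Me3Al, Cp2ZrCl2, CH2Cl2, 25 °C) adds methyl and aluminium syn to give the E-alkenylalane F5, which with n-BuLi and paraformaldehyde gives the 13E allylic alcohol F6. LiAlH4 then removes the auxiliary ester and the route is rejoined at 18.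

Step 14. The ene reaction may also occur at the side-chain alkene (C-12 or C-16) or at C-9, or the alcohol may be over-oxidised to the 7-ketone. Fallback: the hydroxylation is moved to 17, where the side-chain alkene is conjugated to the ester and inert to the ene reaction. SeO2/t-BuOOH on 17 gives the 7α-hydroxy diester F7, and LiAlH4 gives the 7α,15,19-triol F8. TBSCl/imidazole at −20 °C silylates only the unhindered allylic C-15 hydroxyl to give F9. Ac2O/pyridine at 0 °C without DMAP should then acetylate the primary C-19 hydroxyl in preference to the axial secondary 7α-hydroxyl, and the route is rejoined at 21.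

**Further compounds**
F1 | step 6 | (1R,2S,5R)-8-phenylmenthyl (6E,10E)-2,6,10-trimethyl-3,14-dioxopentadeca-6,10-dienoate | CC(C)(c1ccccc1)[C@@H]1CC[C@@H](C)C[C@H]1OC(=O)C(C)C(=O)CC/C(C)=C/CC/C(C)=C/CCC(C)=O
F2 | step 6 | (1R,2S,5R)-8-phenylmenthyl 3,13-dioxo-14,15-dinorlabd-8(17)-en-19-oate | C=C1CC[C@H]2[C@@](C)(C(=O)O[C@@H]3C[C@H](C)CC[C@H]3C(C)(C)c3ccccc3)C(=O)CC[C@]2(C)[C@H]1CCC(C)=O
F3 | step 10 | (1R,2S,5R)-8-phenylmenthyl 13-(diethoxyphosphoryloxy)-15-norlabda-8(17),13-dien-19-oate (terminal enol phosphate, not isolated) | C=C1CC[C@H]2[C@@](C)(C(=O)O[C@@H]3C[C@H](C)CC[C@H]3C(C)(C)c3ccccc3)CCC[C@]2(C)[C@H]1CCC(=C)OP(=O)(OCC)OCC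
F4 | step 10 | (1R,2S,5R)-8-phenylmenthyl 15,16-dinorlabd-8(17)-en-13-yn-19-oate (terminal alkyne) | C=C1CC[C@H]2[C@@](C)(C(=O)O[C@@H]3C[C@H](C)CC[C@H]3C(C)(C)c3ccccc3)CCC[C@]2(C)[C@H]1CCC#C
F5 | step 10 | (1R,2S,5R)-8-phenylmenthyl 14-(dimethylalumanyl)-15-norlabda-8(17),13E-dien-19-oate (alkenylalane, not isolated) | C=C1CC[C@H]2[C@@](C)(C(=O)O[C@@H]3C[C@H](C)CC[C@H]3C(C)(C)c3ccccc3)CCC[C@]2(C)[C@H]1CC/C(C)=C/[Al](C)C
F6 | step 10 | (1R,2S,5R)-8-phenylmenthyl 15-hydroxylabda-8(17),13E-dien-19-oate | C=C1CC[C@H]2[C@@](C)(C(=O)O[C@@H]3C[C@H](C)CC[C@H]3C(C)(C)c3ccccc3)CCC[C@]2(C)[C@H]1CC/C(C)=C/CO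
F7 | step 14 | 15-ethyl 19-[(1R,2S,5R)-8-phenylmenthyl] 7α-hydroxylabda-8(17),13E-diene-15,19-dioate | C=C1[C@H](O)C[C@H]2[C@@](C)(C(=O)O[C@@H]3C[C@H](C)CC[C@H]3C(C)(C)c3ccccc3)CCC[C@]2(C)[C@H]1CC/C(C)=C/C(=O)OCC
F8 | step 14 | labda-8(17),13E-diene-7α,15,19-triol | C=C1[C@H](O)C[C@H]2[C@@](C)(CO)CCC[C@]2(C)[C@H]1CC/C(C)=C/CO
F9 | step 14 | 15-(tert-butyldimethylsilyloxy)labda-8(17),13E-diene-7α,19-diol | C=C1[C@H](O)C[C@H]2[C@@](C)(CO)CCC[C@]2(C)[C@H]1CC/C(C)=C/CO[Si](C)(C)C(C)(C)C
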